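**Strategy.** Ring A (the bromo‑dimethylcyclohexyl acetate ring) is cut into 3‑hydroxy‑2‑pyrone and 2‑methyl‑1‑nitropropene. One base‑catalysed Diels–Alder (Michael–Henry) step joins pyrone C‑6 to the CMe2 carbon and pyrone C‑3 to the future ring CH2. The step exploits the 1,4‑relationship in ring A between the oxygenated quaternary carbon and the CH–Br carbon, together with the exocyclic CH2 on the quaternary carbon. These arrive as pyrone C‑3, C‑6 and C‑2, locked in a bridged lactone that fixes their relative and absolute configuration. The lactone is then turned into an alkyne and alkylated with a Birch‑derived cyclohexadiene; gold‑catalysed enyne cyclisation, lactonisation and a late vinyl‑bromide reduction finish the target.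

Key step: step 1

Assumption: the sense of induction of the (R)‑prolinol‑ether auxiliary (step 9) is as drawn; if it is opposite, the (S)‑auxiliary is used. The cinchona catalyst that gives 3 (step 1) is chosen by trial.

**Step 1**
Reactants: 1 3‑hydroxy‑2H‑pyran‑2‑one; 2 2‑methyl‑1‑nitroprop‑1‑ene
Product: 3 (1S,4S,8R)‑4‑hydroxy‑7,7‑dimethyl‑8‑nitro‑2‑oxabicyclo[2.2.2]oct‑5‑en‑3‑one
Conditions: 9‑O‑benzylcupreidine or 9‑O‑benzylcupreine (10 mol %, using the pseudo‑enantiomer that gives 1S,4S), Et2O, 0 → 23 °C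
Reagents that add atoms: none
Why: The cinchona base deprotonates the 3‑hydroxyl while its 6'‑OH activates the nitroalkene, so the vinylogous enolate carbon C‑6 of the pyrone adds to the CMe2 terminus (Michael) and the nitronate then closes onto the C‑3 ketone of the resulting α‑keto lactone (Henry). The closest known reaction type is the cinchona‑alkaloid‑catalysed [4+2] cycloaddition of 3‑hydroxy‑2‑pyrones with nitroalkenes and enones. The carbocycle closes by a 6‑(enolexo)‑exo‑trig addition after the intermolecular conjugate addition, which leaves the lactone as the third bridge of a bicyclo[2.2.2]octene. The two bridgehead stereocentres (C‑1 with the lactone oxygen, C‑4 with the tertiary OH) can only form as one relative pair, and their absolute sense should be set by the catalyst shielding one face of the pyrone; the nitro‑bearing C‑8 (drawn endo) does not matter because it is removed in step 3. The step needs regioselectivity (C‑6 to the β‑carbon, the nitro carbon to C‑3), which the polarity of the dienolate and of the nitroalkene dictates, and it needs the hindered β,β‑dimethyl acceptor to react, for which the strongly electrophilic nitroalkene is chosen.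

**Step 2**
Reactants: 3
Product: 4 (1S,4S,8R)‑4‑hydroxy‑7,7‑dimethyl‑8‑nitro‑2‑oxabicyclo[2.2.2]octan‑3‑one
Conditions: KO2CN=NCO2K, AcOH, MeOH, 0 → 23 °C
Reagents that add atoms: none
Why: Diimide reduction should add H2 syn to the strained cis‑disubstituted bridge alkene without touching the nitro group or the allylic lactone C–O bond, and it removes the alkene that could otherwise allow retro‑[4+2] loss of CO2; no stereocentre is formed.

**Step 3**
Reactants: 4
Product: 5 (1S,4S)‑4‑hydroxy‑7,7‑dimethyl‑2‑oxabicyclo[2.2.2]octan‑3‑one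
Conditions: Bu3SnH, AIBN, toluene, 110 °C
Reagents that add atoms: none
Why: Radical denitration with tin hydride: Bu3Sn• adds to a nitro oxygen, C–N scission gives the secondary radical, and this takes H from Bu3SnH, so the only stereocentre touched is the one that disappears.

**Step 4**
Reactants: 5
Product: 6 (1S,4S)‑7,7‑dimethyl‑4‑(triethylsilyloxy)‑2‑oxabicyclo[2.2.2]octan‑3‑one
Conditions: Et3SiOTf, 2,6‑lutidine, CH2Cl2, 0 °C
Reagents that add atoms: triethylsilyl trifluoromethanesulfonate, CC[Si](CC)(CC)OS(=O)(=O)C(F)(F)F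
Why: Silylation of the hindered tertiary bridgehead alcohol with a silyl triflate protects it for the hydride and base steps and later keeps the propargylic oxygen inert toward gold; no stereocentre changes.

**Step 5**
Reactants: 6
Product: 7 (1S,4S)‑7,7‑dimethyl‑4‑(triethylsilyloxy)‑2‑oxabicyclo[2.2.2]octan‑3‑ol (lactol; both anomers)
Conditions: i‑Bu2AlH (1.1 equiv), toluene, −78 °C; Rochelle salt work‑up
Reagents that add atoms: none
Why: Partial lactone reduction should stop at the lactol because the tetrahedral aluminium hemiacetal is stable at −78 °C; the anomeric centre is lost in step 6.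

**Step 6**
Reactants: 7
Product: 8 (1S,4S)‑4‑ethynyl‑2,2‑dimethyl‑4‑(triethylsilyloxy)cyclohexan‑1‑ol
Conditions: dimethyl (1‑diazo‑2‑oxopropyl)phosphonate, K2CO3, MeOH, 0 → 23 °C
Reagents that add atoms: dimethyl (1‑diazo‑2‑oxopropyl)phosphonate, COP(=O)(OC)C(=[N+]=[N-])C(C)=O
Why: Seyferth–Gilbert homologation (Bestmann–Ohira reagent): the lactol opens to the α‑silyloxy aldehyde, whose carbon (the former pyrone C‑2) becomes the alkyne carbon on the quaternary centre; that centre is untouched and the secondary alcohol is set free.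

**Step 7**
Reactants: 8
Product: 9 {[(1S,4R)‑4‑bromo‑1‑ethynyl‑3,3‑dimethylcyclohexyl]oxy}(triethyl)silane
Conditions: CBr4, PPh3, 2,6‑lutidine, toluene, 23 → 60 °C
Reagents that add atoms: carbon tetrabromide, BrC(Br)(Br)Br
Why: Appel reaction: bromide displaces the alkoxyphosphonium by SN2 with inversion at the neopentylic carbinol carbon, which should place bromine cis to the silyloxy group; the silyl ether blocks transannular ether formation, though this hindered displacement is slow and may compete with elimination.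

**Step 8**
Reactants: 10 2‑methoxy‑5‑methylbenzoic acid; 11 (R)‑2‑(methoxymethyl)pyrrolidine
Product: 13 [(2R)‑2‑(methoxymethyl)pyrrolidin‑1‑yl](2‑methoxy‑5‑methylphenyl)methanone, via 2‑methoxy‑5‑methylbenzoyl chloride 12 (not isolated)
Conditions: (COCl)2, DMF (cat.), CH2Cl2, 0 → 23 °C; then 11, Et3N, CH2Cl2, 0 °C
Reagents that add atoms: none
Why: N‑Acylation of the secondary amine by the acid chloride; the auxiliary stereocentre is not involved.

**Step 9**
Reactants: 13; 14 1‑bromo‑2‑chloroethane
Product: 16 [(1S)‑1‑(2‑chloroethyl)‑2‑methoxy‑5‑methylcyclohexa‑2,5‑dien‑1‑yl][(2R)‑2‑(methoxymethyl)pyrrolidin‑1‑yl]methanone, via potassium amide enolate 15 (not isolated)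
Conditions: K, NH3(l), THF, t‑BuOH (1 equiv), −78 °C; piperylene; then 14, −78 → 23 °C
Reagents that add atoms: none
Why: Birch reduction–alkylation: reduction and protonation at C‑4 give the chelated amide enolate, which should be alkylated at the bromide end on the face left open by the methoxymethyl‑pyrrolidine auxiliary, setting the quaternary carbon.

**Step 10**
Reactants: 16
Product: 17 [(1S)‑1‑(2‑iodoethyl)‑2‑methoxy‑5‑methylcyclohexa‑2,5‑dien‑1‑yl][(2R)‑2‑(methoxymethyl)pyrrolidin‑1‑yl]methanone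
Conditions: NaI, NaHCO3, acetone, reflux
Reagents that add atoms: sodium iodide, [Na+].[I-]
Why: Finkelstein exchange (SN2) driven by precipitation of NaCl; the buffered neutral medium should preserve the enol ether, and no stereocentre is involved.

**Step 11**
Reactants: 9; 17
Product: 20 (2S)‑2‑{4‑[(1S,4R)‑4‑bromo‑3,3‑dimethyl‑1‑(triethylsilyloxy)cyclohexyl]but‑3‑yn‑1‑yl}‑2‑{[(2R)‑2‑(methoxymethyl)pyrrolidin‑1‑yl]carbonyl}‑4‑methylcyclohex‑3‑en‑1‑one, via lithium acetylide 18 (not isolated), via coupled enol ether 19 (not isolated)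
Conditions: n‑BuLi, THF, −78 °C; then 17, HMPA, −78 → 23 °C; then aq. oxalic acid, THF, 23 °C
Reagents that add atoms: water, O
Why: Acetylide alkylation (SN2 at the primary iodide) joins the fragments, and mild acid hydrolysis of the 1‑methoxydiene then gives the β,γ‑unsaturated ketone without moving the ring alkene or cleaving the tertiary silyl ether; no stereocentre is formed.

**Step 12**
Reactants: 20
Product: 21 cis‑fused 1‑[(Z)‑(ring A)methylidene]‑7‑hydroxy‑7‑methyl‑3a‑{[(2R)‑2‑(methoxymethyl)pyrrolidin‑1‑yl]carbonyl}octahydro‑4H‑inden‑4‑one (H‑7a cis to the carboxamide; 7‑OH cis to the carboxamide)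
Conditions: Ph3PAuNTf2 (5 mol %), 1,4‑dioxane/H2O (10:1), 23 °C
Reagents that add atoms: water, O
Why: Gold‑catalysed 5‑exo‑dig hydroxycyclisation of the 1,6‑enyne: the ring alkene CH attacks the activated alkyne on the face of the tether (cis ring fusion, new CH stereocentre); water, or the amide oxygen followed by hydrolysis, then opens the cyclopropyl gold carbene at the tertiary carbon anti to the new C–C bond, setting the carbinol syn to the carboxamide, and protodeauration leaves the (Z)‑alkene.

**Step 13**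
Reactants: 21
Product: 22 cis‑fused 1‑[(ring A)methyl]‑7‑hydroxy‑7‑methyl‑3a‑{[(2R)‑2‑(methoxymethyl)pyrrolidin‑1‑yl]carbonyl}octahydro‑4H‑inden‑4‑one (H‑1 cis to H‑7a)
Conditions: H2 (4 atm), Rh/Al2O3, EtOAc, 23 °C
Reagents that add atoms: none
Why: Heterogeneous hydrogenation should deliver hydrogen to the exocyclic alkene from the face of the ring‑fusion hydrogen, the other face being screened by the adjacent quaternary carbinol carbon; this sets the cyclopentane CH with the side chain cis to the six‑membered ring, and Rh on alumina spares the allylic silyl ether, the C–Br bond and the ketone.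

**Step 14**
Reactants: 22
Product: 23 tricyclic hydroxy lactone ketone (γ‑lactone from the angular carboxyl to the tertiary oxygen; free tertiary OH on ring A)
Conditions: TsOH·H2O (1.5 equiv), MeCN, 45 °C
Reagents that add atoms: none
Why: Acid‑promoted N→O acyl transfer: the tertiary hydroxyl, held 1,3‑diaxial to the carboxamide, attacks the protonated amide and the auxiliary leaves as its ammonium salt, closing the bridged γ‑lactone at centres that are already fixed; the same acid removes the triethylsilyl group.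

**Step 15**
Reactants: 23
Product: 24 tricyclic lactone ketone tertiary acetate
Conditions: Ac2O, DMAP, Et3N, CH2Cl2, 40 °C
Reagents that add atoms: acetic anhydride, CC(=O)OC(C)=O
Why: DMAP‑catalysed acylation of the only free hydroxyl (the tertiary one); no stereocentre changes.

**Step 16**
Reactants: 24
Product: 25 vinyl bromide (C(Br)=CH in place of the ketone C(=O)–CH2)
Conditions: (PhO)3P, Br2, Et3N, CH2Cl2, −60 → 40 °C
Reagents that add atoms: bromine, BrBr
Why: Ketone‑to‑vinyl‑bromide conversion with triphenyl phosphite dibromide: the activated ketone takes up bromide and loses HBr toward the only enolisable side, since the other α‑carbon is quaternary.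

**Step 17**
Reactants: 25
Product: 26 target, the dibromo lactone acetate
Conditions: Mn(dpm)3 [tris(2,2,6,6‑tetramethylheptane‑3,5‑dionato)manganese] (10 mol %), PhSiH3, t‑BuOOH, i‑PrOH, 23 °C
Reagents that add atoms: none
Why: Metal‑hydride hydrogen‑atom‑transfer hydrogenation: H• adds to the CH terminus and the α‑bromo radical should take its second hydrogen axially, leaving bromine equatorial (cis to the lactone carbonyl) and avoiding a 1,3‑diaxial clash with the cyclopentane carbon; this method is known to retain vinyl and alkyl C–Br bonds.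

**Compound list**

1 | 3‑hydroxy‑2H‑pyran‑2‑one | O=C1OC=CC=C1O | starting material
2 | 2‑methyl‑1‑nitroprop‑1‑ene | CC(C)=C[N+](=O)[O-] | starting material
3 | (1S,4S,8R)‑4‑hydroxy‑7,7‑dimethyl‑8‑nitro‑2‑oxabicyclo[2.2.2]oct‑5‑en‑3‑one | O=C1O[C@H]2C=C[C@]1(O)[C@H]([N+](=O)[O-])C2(C)C | intermediate
4 | (1S,4S,8R)‑4‑hydroxy‑7,7‑dimethyl‑8‑nitro‑2‑oxabicyclo[2.2.2]octan‑3‑one | O=C1O[C@H]2CC[C@]1(O)[C@H]([N+](=O)[O-])C2(C)C | intermediate
5 | (1S,4S)‑4‑hydroxy‑7,7‑dimethyl‑2‑oxabicyclo[2.2.2]octan‑3‑one | O=C1O[C@H]2CC[C@]1(O)CC2(C)C | intermediate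
6 | (1S,4S)‑7,7‑dimethyl‑4‑(triethylsilyloxy)‑2‑oxabicyclo[2.2.2]octan‑3‑one | O=C1O[C@H]2CC[C@]1(O[Si](CC)(CC)CC)CC2(C)C | intermediate
7 | (1S,4S)‑7,7‑dimethyl‑4‑(triethylsilyloxy)‑2‑oxabicyclo[2.2.2]octan‑3‑ol (both anomers) | OC1O[C@H]2CC[C@]1(O[Si](CC)(CC)CC)CC2(C)C | intermediate
8 | (1S,4S)‑4‑ethynyl‑2,2‑dimethyl‑4‑(triethylsilyloxy)cyclohexan‑1‑ol | C#C[C@]1(O[Si](CC)(CC)CC)CC[C@H](O)C(C)(C)C1 | intermediate
9 | {[(1S,4R)‑4‑bromo‑1‑ethynyl‑3,3‑dimethylcyclohexyl]oxy}(triethyl)silane | C#C[C@]1(O[Si](CC)(CC)CC)CC[C@@H](Br)C(C)(C)C1 | intermediate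
10 | 2‑methoxy‑5‑methylbenzoic acid | COc1ccc(C)cc1C(=O)O | starting material
11 | (R)‑2‑(methoxymethyl)pyrrolidine | COC[C@H]1CCCN1 | starting material
12 | 2‑methoxy‑5‑methylbenzoyl chloride | COc1ccc(C)cc1C(Cl)=O | intermediate
13 | [(2R)‑2‑(methoxymethyl)pyrrolidin‑1‑yl](2‑methoxy‑5‑methylphenyl)methanone | COC[C@H]1CCCN1C(=O)c1cc(C)ccc1OC | intermediate
14 | 1‑bromo‑2‑chloroethane | ClCCBr | starting material
15 | potassium amide enolate from Birch reduction of 13 | [K+].[O-]C(N1CCC[C@@H]1COC)=C1C=C(C)CC=C1OC | intermediate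
16 | [(1S)‑1‑(2‑chloroethyl)‑2‑methoxy‑5‑methylcyclohexa‑2,5‑dien‑1‑yl][(2R)‑2‑(methoxymethyl)pyrrolidin‑1‑yl]methanone | ClCC[C@@]1(C(=O)N2CCC[C@@H]2COC)C(OC)=CCC(C)=C1 | intermediate
17 | [(1S)‑1‑(2‑iodoethyl)‑2‑methoxy‑5‑methylcyclohexa‑2,5‑dien‑1‑yl][(2R)‑2‑(methoxymethyl)pyrrolidin‑1‑yl]methanone | ICC[C@@]1(C(=O)N2CCC[C@@H]2COC)C(OC)=CCC(C)=C1 | intermediate
18 | lithium acetylide of 9 | [Li+].[C-]#C[C@]1(O[Si](CC)(CC)CC)CC[C@@H](Br)C(C)(C)C1 | intermediate
19 | coupled enol ether (alkylation product before hydrolysis) | CC[Si](CC)(CC)O[C@@]1(C#CCC[C@@]2(C(=O)N3CCC[C@@H]3COC)C(OC)=CCC(C)=C2)CC[C@@H](Br)C(C)(C)C1 | intermediate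
20 | (2S)‑2‑{4‑[(1S,4R)‑4‑bromo‑3,3‑dimethyl‑1‑(triethylsilyloxy)cyclohexyl]but‑3‑yn‑1‑yl}‑2‑{[(2R)‑2‑(methoxymethyl)pyrrolidin‑1‑yl]carbonyl}‑4‑methylcyclohex‑3‑en‑1‑one | CC[Si](CC)(CC)O[C@@]1(C#CCC[C@@]2(C(=O)N3CCC[C@@H]3COC)C(=O)CCC(C)=C2)CC[C@@H](Br)C(C)(C)C1 | intermediate
21 | cis‑hydrindanone hydroxy amide with (Z)‑exocyclic alkene | CC[Si](CC)(CC)O[C@@]1(/C=C2/CC[C@@]3(C(=O)N4CCC[C@@H]4COC)C(=O)CC[C@](C)(O)[C@@H]23)CC[C@@H](Br)C(C)(C)C1 | intermediate
22 | saturated cis‑hydrindanone hydroxy amide | CC[Si](CC)(CC)O[C@@]1(C[C@H]2CC[C@@]3(C(=O)N4CCC[C@@H]4COC)C(=O)CC[C@](C)(O)[C@@H]23)CC[C@@H](Br)C(C)(C)C1 | intermediate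
23 | tricyclic hydroxy lactone ketone | O[C@@]1(C[C@H]2CC[C@@]34C(=O)O[C@@](C)(CCC3=O)[C@@H]24)CC[C@@H](Br)C(C)(C)C1 | intermediate
24 | tricyclic lactone ketone tertiary acetate | CC(=O)O[C@@]1(C[C@H]2CC[C@@]34C(=O)O[C@@](C)(CCC3=O)[C@@H]24)CC[C@@H](Br)C(C)(C)C1 | intermediate
25 | vinyl bromide | CC(=O)O[C@@]1(C[C@H]2CC[C@@]34C(=O)O[C@@](C)(CC=C3Br)[C@@H]24)CC[C@@H](Br)C(C)(C)C1 | intermediate
26 | target dibromo lactone acetate | CC(=O)O[C@@]1(C[C@H]2CC[C@@]34C(=O)O[C@@](C)(CC[C@H]3Br)[C@@H]24)CC[C@@H](Br)C(C)(C)C1 | target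

**Count and risks**

Total step count: 17. Longest linear sequence: 14 steps (steps 1–7, then 11–17).

The three steps most likely to fail:

- **Step 1.** The conjugate addition onto the hindered β,β‑dimethyl nitroalkene may be too slow, or the facial discrimination on the pyrone too weak. Fallback: starting from 1, the dienophile is changed to 3‑methylbut‑2‑enal under iminium activation with a 9‑amino‑9‑deoxy‑epi‑cinchona primary amine salt, which should give (1S,4S,8R)‑4‑hydroxy‑7,7‑dimethyl‑3‑oxo‑2‑oxabicyclo[2.2.2]oct‑5‑ene‑8‑carbaldehyde F1. Diimide reduction gives the saturated aldehyde (1S,4S,8R)‑4‑hydroxy‑7,7‑dimethyl‑3‑oxo‑2‑oxabicyclo[2.2.2]octane‑8‑carbaldehyde F2, and decarbonylation with RhCl(PPh3)3 in hot toluene returns to the route at 5.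
- **Step 14.** The acyl transfer may stall because the lactone is trans‑fused to the cyclopentane and strained, and the tertiary alcohols may dehydrate under acid. Fallback: starting from 22, the tertiary alcohol is deliberately dehydrated (Burgess reagent) to the exocyclic methylene amide F3 (its endocyclic isomer converges). Kinetic iodolactonisation (I2, NaHCO3, MeCN/H2O) with the amide oxygen gives the iodomethyl lactone F4 and frees the auxiliary. Bu3SnH removes the iodine to give the silyl lactone ketone F5, and HF·pyridine removes the silyl group, returning to the route at 23.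
- **Step 17.** Hydrogen may be delivered to the wrong face of the α‑bromo radical, or bromine may be lost by reduction. Fallback: starting from 24, the ketone is reduced with LiBH(s‑Bu)3 by equatorial attack to the axial alcohol F6, and an Appel reaction (CBr4, PPh3) with inversion gives the equatorial bromide, returning to the route at 26.

**Further compounds**

F1 | step 1 | (1S,4S,8R)‑4‑hydroxy‑7,7‑dimethyl‑3‑oxo‑2‑oxabicyclo[2.2.2]oct‑5‑ene‑8‑carbaldehyde | O=C1O[C@H]2C=C[C@]1(O)[C@H](C=O)C2(C)C
F2 | step 1 | (1S,4S,8R)‑4‑hydroxy‑7,7‑dimethyl‑3‑oxo‑2‑oxabicyclo[2.2.2]octane‑8‑carbaldehyde | O=C1O[C@H]2CC[C@]1(O)[C@H](C=O)C2(C)C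
F3 | step 14 | exocyclic methylene amide from dehydration of 22 | CC[Si](CC)(CC)O[C@@]1(C[C@H]2CC[C@@]3(C(=O)N4CCC[C@@H]4COC)C(=O)CCC(=C)[C@@H]23)CC[C@@H](Br)C(C)(C)C1
F4 | step 14 | iodomethyl lactone | CC[Si](CC)(CC)O[C@@]1(C[C@H]2CC[C@@]34C(=O)O[C@@](CI)(CCC3=O)[C@@H]24)CC[C@@H](Br)C(C)(C)C1
F5 | step 14 | silyl lactone ketone | CC[Si](CC)(CC)O[C@@]1(C[C@H]2CC[C@@]34C(=O)O[C@@](C)(CCC3=O)[C@@H]24)CC[C@@H](Br)C(C)(C)C1
F6 | step 17 | axial alcohol from reduction of 24 | CC(=O)O[C@@]1(C[C@H]2CC[C@@]34C(=O)O[C@@](C)(CC[C@@H]3O)[C@@H]24)CC[C@@H](Br)C(C)(C)C1
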